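Retrosynthetic cuts: the two O–Si bonds and the O4'–prenyl bond; the C5'–CMe2 bond (retro-Claisen, back to a 4'-O-prenyl ether); then ring C at O1–C2 and at C3–C4.
Feature used: C4 of ring C is the benzylic carbon on C4a, ortho to the O1-bearing C8a of ring A, so O1–C8a–C4a–C4 can enter as an ortho-quinone methide that takes up C3 and C2 from a ring B arylacetaldehyde.
Forward order: 2,4-dihydroxybenzaldehyde supplies ring A (as a sulfone) and ring B (as an arylacetaldehyde); their amine-catalysed (4+2) union closes ring C as a lactol; hydride opening and Mitsunobu re-closure give the chroman; Claisen shift, O-prenylation and desilylation finish ring B.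
Stereochemistry: C3 is the only stereocentre; it is set as (R) by the chiral secondary amine in the ring-forming step and is neither deprotonated nor substituted afterwards.

Key step: step 8

Remark: the sense of induction is assigned from the usual s-trans (E)-enamine model; should it prove opposite, the (S)-catalyst would be used with no other change.

Step 1
Reactants: 1 2,4-dihydroxybenzaldehyde
Product: 2 2-hydroxy-4-(triisopropylsilyloxy)benzaldehyde
Conditions: TIPSCl (1.05 equiv), imidazole, CH2Cl2, 0 °C to rt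
Reagents that add atoms: chlorotriisopropylsilane (TIPSCl), CC(C)[Si](Cl)(C(C)C)C(C)C
Why: Silyl ether formation, selective for the 4-OH because it is the more acidic and unhindered phenol while the 2-OH is tied up in a hydrogen bond to the aldehyde.

Step 2
Reactants: 2 2-hydroxy-4-(triisopropylsilyloxy)benzaldehyde
Product: 3 2-(hydroxymethyl)-5-(triisopropylsilyloxy)phenol
Conditions: NaBH4, MeOH–THF, 0 °C; used crude
Reagents that add atoms: none
Why: Hydride reduction of the aldehyde by NaBH4, which aryl triisopropylsilyl ethers tolerate in cold methanol.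

Step 3
Reactants: 3 2-(hydroxymethyl)-5-(triisopropylsilyloxy)phenol; 4 sodium p-toluenesulfinate
Product: 5 2-(tosylmethyl)-5-(triisopropylsilyloxy)phenol
Conditions: 4 (3 equiv), HCO2H, THF–H2O, rt
Reagents that add atoms: sodium p-toluenesulfinate 4, Cc1ccc(cc1)S(=O)[O-].[Na+]
Why: SN1-type substitution in which formic acid ionises the 2,4-dioxygenated benzylic alcohol to a stabilised o-hydroxybenzyl cation that excess sulfinate should capture at sulfur faster than the electron-rich ring can, the usual access to 2-(sulfonylmethyl)phenols from salicyl alcohols.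

Step 4
Reactants: 1 2,4-dihydroxybenzaldehyde; 6 prenyl bromide (1-bromo-3-methylbut-2-ene)
Product: 7 2-hydroxy-4-(3-methylbut-2-enyloxy)benzaldehyde
Conditions: 6 (1.05 equiv), K2CO3, acetone, rt to 50 °C
Reagents that add atoms: prenyl bromide 6, CC(C)=CCBr
Why: Williamson etherification, selective for the 4-OH because the chelated 2-OH is less acidic and less nucleophilic.

Step 5
Reactants: 7 2-hydroxy-4-(3-methylbut-2-enyloxy)benzaldehyde
Product: 8 4-(3-methylbut-2-enyloxy)-2-(triisopropylsilyloxy)benzaldehyde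
Conditions: TIPSCl, imidazole, DMF, rt to 40 °C
Reagents that add atoms: chlorotriisopropylsilane (TIPSCl), CC(C)[Si](Cl)(C(C)C)C(C)C
Why: Silyl ether formation on the remaining chelated phenol under the imidazole/DMF protocol, giving a bulky group that later keeps the ring B oxygen out of ring closures and shields C3' in the Claisen step.

Step 6
Reactants: 8 4-(3-methylbut-2-enyloxy)-2-(triisopropylsilyloxy)benzaldehyde
Product: 9 triisopropyl[2-(2-methoxyvinyl)-5-(3-methylbut-2-enyloxy)phenoxy]silane (E/Z mixture)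
Conditions: Ph3P(CH2OMe)Cl (1.3 equiv), KOtBu (1.2 equiv), THF, 0 °C; then 8, 0 °C to rt
Reagents that add atoms: (methoxymethyl)triphenylphosphonium chloride, COC[P+](c1ccccc1)(c1ccccc1)c1ccccc1.[Cl-]
Why: Wittig reaction with (methoxymethylene)triphenylphosphorane adds the one carbon as an enol ether, both geometric isomers of which converge in step 7, and the ylide, kept free of excess alkoxide, leaves the aryl silyl ether alone.

Step 7
Reactants: 9 triisopropyl[2-(2-methoxyvinyl)-5-(3-methylbut-2-enyloxy)phenoxy]silane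
Product: 10 2-[4-(3-methylbut-2-enyloxy)-2-(triisopropylsilyloxy)phenyl]acetaldehyde
Conditions: 2 M aq. HCl, THF, 40 °C; extracted and used at once without chromatography
Reagents that add atoms: water, O
Why: Acid-catalysed enol ether hydrolysis (C-protonation, hydration of the oxocarbenium ion, loss of methanol) in dilute aqueous acid, which should spare the aryl prenyl and silyl ethers, the silyl group also preventing closure of the ring B oxygen to a benzofuran.

Step 8
Reactants: 5 2-(tosylmethyl)-5-(triisopropylsilyloxy)phenol; 10 2-[4-(3-methylbut-2-enyloxy)-2-(triisopropylsilyloxy)phenyl]acetaldehyde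
Product: 14 (3R)-3-[4-(3-methylbut-2-enyloxy)-2-(triisopropylsilyloxy)phenyl]-7-(triisopropylsilyloxy)chroman-2-ol as a mixture of C2 anomers, via ortho-quinone methide 11 (not isolated), via enamine 12 (not isolated), via aminal 13 (not isolated)
Conditions: (R)-2-[diphenyl(trimethylsilyloxy)methyl]pyrrolidine (20 mol %), NaHCO3 (sat. aq.), CH2Cl2, 0 °C to rt; crude 14 taken directly into step 9
Reagents that add atoms: water, O (the lactol hydroxyl oxygen, delivered when aminal 13 is hydrolysed)
Why: NaHCO3 turns 5 into its phenoxide, which expels p-toluenesulfinate (E1cB, pushed by the para silyloxy group) to release ortho-quinone methide 11 slowly, while 10 and the amine condense to the (E)-enamine 12; C3 of 12 adds to the exocyclic CH2 of 11 (C3–C4 bond, rearomatising ring A), the phenoxide closes on the iminium carbon (O1–C2 bond) to give aminal 13, and water releases lactol 14 and the catalyst. This is the known secondary-amine-catalysed formal (4+2) annulation of enolisable aldehydes with ortho-quinone methides generated from 2-(sulfonylmethyl)phenols, a stepwise inverse-electron-demand oxa-Diels–Alder reaction. Ring C closes by 6-exo-trig attack of the phenoxide oxygen on the iminium carbon. C3 is set by the catalyst: in the s-trans (E)-enamine the diphenyl(trimethylsilyloxy)methyl group shields one face, and attack on the open face with the (R)-catalyst should give (3R), while C2 forms as both anomers and is erased in step 9. The step needs enamine C-alkylation to outrun self-aldol of 10 and oligomerisation of 11, which the unhindered and strongly electrophilic CH2 terminus of 11 and its slow release should secure, and it needs the α-aryl centre to survive, which the ring A phenol secures by locking the aldehyde as the lactol (the hindered α,α-disubstituted open form re-forms an enamine only reluctantly).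

Step 9
Reactants: 14 (3R)-3-[4-(3-methylbut-2-enyloxy)-2-(triisopropylsilyloxy)phenyl]-7-(triisopropylsilyloxy)chroman-2-ol
Product: 15 2-{(2R)-3-hydroxy-2-[4-(3-methylbut-2-enyloxy)-2-(triisopropylsilyloxy)phenyl]propyl}-5-(triisopropylsilyloxy)phenol
Conditions: NaBH4, MeOH–THF, 0 °C
Reagents that add atoms: none
Why: Hydride reduction of the hydroxy aldehyde that the lactol exposes by ring–chain tautomerism, which is fast at 0 °C and turns the epimerisable α-aryl aldehyde into a configurationally safe primary alcohol.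

Step 10
Reactants: 15 2-{(2R)-3-hydroxy-2-[4-(3-methylbut-2-enyloxy)-2-(triisopropylsilyloxy)phenyl]propyl}-5-(triisopropylsilyloxy)phenol
Product: 16 (3R)-3-[4-(3-methylbut-2-enyloxy)-2-(triisopropylsilyloxy)phenyl]-7-(triisopropylsilyloxy)chroman
Conditions: PPh3, DIAD, THF, 0 °C to rt
Reagents that add atoms: none
Why: Intramolecular Mitsunobu etherification in which the primary alcohol, activated as its alkoxyphosphonium ion, is displaced (6-exo-tet) by the ring A phenol, the only free one because the ring B oxygen is silylated, at a carbon that is not the stereocentre.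

Step 11
Reactants: 16 (3R)-3-[4-(3-methylbut-2-enyloxy)-2-(triisopropylsilyloxy)phenyl]-7-(triisopropylsilyloxy)chroman
Product: 17 2-(2-methylbut-3-en-2-yl)-5-(triisopropylsilyloxy)-4-[(3R)-7-(triisopropylsilyloxy)chroman-3-yl]phenol
Conditions: PhNEt2 (degassed), 190 °C, sealed tube
Reagents that add atoms: none
Why: Aromatic Claisen rearrangement ([3,3]-sigmatropic shift, then tautomerisation) should carry the prenyl group with allylic inversion to C5', since the other ortho carbon C3' is crowded by the 2'-silyloxy group and the para carbon C1' is substituted, while the basic solvent holds back acid-catalysed closure of the new phenol onto the olefin.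

Step 12
Reactants: 17 2-(2-methylbut-3-en-2-yl)-5-(triisopropylsilyloxy)-4-[(3R)-7-(triisopropylsilyloxy)chroman-3-yl]phenol; 6 prenyl bromide
Product: 18 (3R)-3-[5-(2-methylbut-3-en-2-yl)-4-(3-methylbut-2-enyloxy)-2-(triisopropylsilyloxy)phenyl]-7-(triisopropylsilyloxy)chroman
Conditions: 6, K2CO3, acetone, 50 °C
Reagents that add atoms: prenyl bromide 6, CC(C)=CCBr
Why: Williamson etherification of the single free phenol, under carbonate in acetone, conditions too mild to cleave aryl triisopropylsilyl ethers.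

Step 13
Reactants: 18 (3R)-3-[5-(2-methylbut-3-en-2-yl)-4-(3-methylbut-2-enyloxy)-2-(triisopropylsilyloxy)phenyl]-7-(triisopropylsilyloxy)chroman
Product: 19 Manuifolin D, (3R)-3-[2-hydroxy-5-(2-methylbut-3-en-2-yl)-4-(3-methylbut-2-enyloxy)phenyl]chroman-7-ol
Conditions: Bu4NF (2.5 equiv), AcOH (2.5 equiv), THF, 0 °C
Reagents that add atoms: none
Why: Fluoride-induced cleavage of both aryl silyl ethers, driven by the strong Si–F bond and buffered with acetic acid so that the electron-rich phenoxides are protonated as they form, with the prenyl ether and both olefins inert.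

Compound list
1 | 2,4-dihydroxybenzaldehyde | O=Cc1ccc(O)cc1O | starting material
2 | 2-hydroxy-4-(triisopropylsilyloxy)benzaldehyde | O=Cc1ccc(O[Si](C(C)C)(C(C)C)C(C)C)cc1O | intermediate
3 | 2-(hydroxymethyl)-5-(triisopropylsilyloxy)phenol | OCc1ccc(O[Si](C(C)C)(C(C)C)C(C)C)cc1O | intermediate
4 | sodium p-toluenesulfinate | Cc1ccc(cc1)S(=O)[O-].[Na+] | starting material
5 | 2-(tosylmethyl)-5-(triisopropylsilyloxy)phenol | Cc1ccc(cc1)S(=O)(=O)Cc1ccc(O[Si](C(C)C)(C(C)C)C(C)C)cc1O | intermediate
6 | prenyl bromide (1-bromo-3-methylbut-2-ene) | CC(C)=CCBr | starting material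
7 | 2-hydroxy-4-(3-methylbut-2-enyloxy)benzaldehyde | O=Cc1ccc(OCC=C(C)C)cc1O | intermediate
8 | 4-(3-methylbut-2-enyloxy)-2-(triisopropylsilyloxy)benzaldehyde | O=Cc1ccc(OCC=C(C)C)cc1O[Si](C(C)C)(C(C)C)C(C)C | intermediate
9 | triisopropyl[2-(2-methoxyvinyl)-5-(3-methylbut-2-enyloxy)phenoxy]silane (E/Z mixture) | COC=Cc1ccc(OCC=C(C)C)cc1O[Si](C(C)C)(C(C)C)C(C)C | intermediate
10 | 2-[4-(3-methylbut-2-enyloxy)-2-(triisopropylsilyloxy)phenyl]acetaldehyde | O=CCc1ccc(OCC=C(C)C)cc1O[Si](C(C)C)(C(C)C)C(C)C | intermediate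
11 | 6-methylidene-3-(triisopropylsilyloxy)cyclohexa-2,4-dien-1-one (ortho-quinone methide) | C=C1C=CC(O[Si](C(C)C)(C(C)C)C(C)C)=CC1=O | intermediate
12 | (2R)-2-[diphenyl(trimethylsilyloxy)methyl]-1-{(E)-2-[4-(3-methylbut-2-enyloxy)-2-(triisopropylsilyloxy)phenyl]vinyl}pyrrolidine (enamine) | CC(C)=CCOc1ccc(/C=C/N2CCC[C@@H]2C(c2ccccc2)(c2ccccc2)O[Si](C)(C)C)c(O[Si](C(C)C)(C(C)C)C(C)C)c1 | intermediate
13 | (2R)-2-[diphenyl(trimethylsilyloxy)methyl]-1-{(3R)-3-[4-(3-methylbut-2-enyloxy)-2-(triisopropylsilyloxy)phenyl]-7-(triisopropylsilyloxy)chroman-2-yl}pyrrolidine (aminal, C2 of the chroman undefined) | CC(C)=CCOc1ccc([C@@H]2C(N3CCC[C@@H]3C(c3ccccc3)(c3ccccc3)O[Si](C)(C)C)Oc3cc(O[Si](C(C)C)(C(C)C)C(C)C)ccc3C2)c(O[Si](C(C)C)(C(C)C)C(C)C)c1 | intermediate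
14 | (3R)-3-[4-(3-methylbut-2-enyloxy)-2-(triisopropylsilyloxy)phenyl]-7-(triisopropylsilyloxy)chroman-2-ol (both anomers at C2) | CC(C)=CCOc1ccc([C@@H]2C(O)Oc3cc(O[Si](C(C)C)(C(C)C)C(C)C)ccc3C2)c(O[Si](C(C)C)(C(C)C)C(C)C)c1 | intermediate
15 | 2-{(2R)-3-hydroxy-2-[4-(3-methylbut-2-enyloxy)-2-(triisopropylsilyloxy)phenyl]propyl}-5-(triisopropylsilyloxy)phenol | CC(C)=CCOc1ccc([C@H](CO)Cc2ccc(O[Si](C(C)C)(C(C)C)C(C)C)cc2O)c(O[Si](C(C)C)(C(C)C)C(C)C)c1 | intermediate
16 | (3R)-3-[4-(3-methylbut-2-enyloxy)-2-(triisopropylsilyloxy)phenyl]-7-(triisopropylsilyloxy)chroman | CC(C)=CCOc1ccc([C@@H]2COc3cc(O[Si](C(C)C)(C(C)C)C(C)C)ccc3C2)c(O[Si](C(C)C)(C(C)C)C(C)C)c1 | intermediate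
17 | 2-(2-methylbut-3-en-2-yl)-5-(triisopropylsilyloxy)-4-[(3R)-7-(triisopropylsilyloxy)chroman-3-yl]phenol | C=CC(C)(C)c1cc([C@@H]2COc3cc(O[Si](C(C)C)(C(C)C)C(C)C)ccc3C2)c(O[Si](C(C)C)(C(C)C)C(C)C)cc1O | intermediate
18 | (3R)-3-[5-(2-methylbut-3-en-2-yl)-4-(3-methylbut-2-enyloxy)-2-(triisopropylsilyloxy)phenyl]-7-(triisopropylsilyloxy)chroman | C=CC(C)(C)c1cc([C@@H]2COc3cc(O[Si](C(C)C)(C(C)C)C(C)C)ccc3C2)c(O[Si](C(C)C)(C(C)C)C(C)C)cc1OCC=C(C)C | intermediate
19 | Manuifolin D, (3R)-3-[2-hydroxy-5-(2-methylbut-3-en-2-yl)-4-(3-methylbut-2-enyloxy)phenyl]chroman-7-ol | C=CC(C)(C)c1cc([C@@H]2COc3cc(O)ccc3C2)c(O)cc1OCC=C(C)C | target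

Total step count: 13. Longest linear sequence: 10 steps (steps 4 to 13, from 1 through the ring B arm).

Steps most likely to fail

Step 8. What may go wrong: oligomerisation of the unsubstituted ortho-quinone methide before the enamine captures it, aldol self-condensation of the arylacetaldehyde, or erosion of the C3 configuration through ring-opening of the lactol and renewed enamine formation. The fallback is an auxiliary-controlled enolate alkylation that makes the same C3–C4 bond and leaves O1–C2 to the Mitsunobu step; it sets out from 10 and 2 and comes back to the route at 15. Aldehyde 10 would be oxidised under Pinnick conditions (NaClO2, NaH2PO4, 2-methyl-2-butene, tBuOH–H2O) to 2-[4-(3-methylbut-2-enyloxy)-2-(triisopropylsilyloxy)phenyl]acetic acid F1. Pivaloyl chloride and Et3N would convert it into the mixed pivalic anhydride F2 (not isolated), and (R)-4-benzyl-2-oxazolidinone with LiCl would then give the N-arylacetyl oxazolidinone F3. In parallel, 2 would be O-allylated (allyl bromide, K2CO3, acetone) to 2-(allyloxy)-4-(triisopropylsilyloxy)benzaldehyde F4, reduced (NaBH4, MeOH) to [2-(allyloxy)-4-(triisopropylsilyloxy)phenyl]methanol F5 and converted (CBr4, PPh3, CH2Cl2, 0 °C) into the benzylic bromide F6, to be used at once. The sodium enolate of F3 (NaN(SiMe3)2, THF, −78 °C) would be alkylated by F6 on the face remote from the benzyl group of the auxiliary to give the (2R)-configured imide F7. LiBH4 (THF–MeOH, 0 °C) would cleave the auxiliary to give the primary alcohol F8. Pd(PPh3)4 with morpholine would then remove the allyl group, the more substituted prenyl ether ionising far more slowly with zerovalent palladium, to give 15.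

Step 11. What may go wrong: migration to C3' in competition with C5', ring closure of the new phenol onto its 1,1-dimethylallyl neighbour, or thermal loss of the prenyl group, all on a late intermediate. The fallback moves the sigmatropic shift to the start of the ring B arm, where the para formyl group makes the phenol less prone to ring closure and the material is cheap; it sets out from 8 and comes back at 18. Heating 8 in PhNEt2 at 190 °C would give 4-hydroxy-5-(2-methylbut-3-en-2-yl)-2-(triisopropylsilyloxy)benzaldehyde F9. Prenyl bromide 6 and K2CO3 in acetone would give the prenyl ether F10, the Wittig reaction of step 6 the enol ether F11, and the hydrolysis of step 7 the arylacetaldehyde F12. Under the conditions of step 8, F12 and 5 would combine through 11, the enamine F13 and the aminal F14 to the lactol F15. NaBH4 would give the diol F16, and the Mitsunobu closure of step 10 would give 18, which needs only step 13.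

Step 7. What may go wrong: acid-induced loss of the prenyl group, or aldol self-condensation of the product while the enol ether hydrolyses slowly. The fallback is a homologation by hydroboration and oxidation that uses no acid; it sets out from 8 and comes back at 10. Methylenation of 8 (Ph3PCH3Br, KOtBu, THF) would give the styrene F17. 9-BBN (THF, rt), which leaves the trisubstituted prenyl olefin alone, would give the B-alkyl borane F18 (not isolated), and NaBO3·4H2O would oxidise it to the 2-arylethanol F19. Dess–Martin periodinane buffered with NaHCO3 in CH2Cl2 would give 10.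

Further compounds
F1 | step 8 | 2-[4-(3-methylbut-2-enyloxy)-2-(triisopropylsilyloxy)phenyl]acetic acid | OC(=O)Cc1ccc(OCC=C(C)C)cc1O[Si](C(C)C)(C(C)C)C(C)C
F2 | step 8 | 2,2-dimethylpropanoic 2-[4-(3-methylbut-2-enyloxy)-2-(triisopropylsilyloxy)phenyl]acetic anhydride | CC(C)(C)C(=O)OC(=O)Cc1ccc(OCC=C(C)C)cc1O[Si](C(C)C)(C(C)C)C(C)C
F3 | step 8 | (4R)-4-benzyl-3-{2-[4-(3-methylbut-2-enyloxy)-2-(triisopropylsilyloxy)phenyl]acetyl}oxazolidin-2-one | O=C(Cc1ccc(OCC=C(C)C)cc1O[Si](C(C)C)(C(C)C)C(C)C)N1C(=O)OC[C@H]1Cc1ccccc1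
F4 | step 8 | 2-(allyloxy)-4-(triisopropylsilyloxy)benzaldehyde | O=Cc1ccc(O[Si](C(C)C)(C(C)C)C(C)C)cc1OCC=C
F5 | step 8 | [2-(allyloxy)-4-(triisopropylsilyloxy)phenyl]methanol | OCc1ccc(O[Si](C(C)C)(C(C)C)C(C)C)cc1OCC=C
F6 | step 8 | [3-(allyloxy)-4-(bromomethyl)phenoxy]triisopropylsilane | BrCc1ccc(O[Si](C(C)C)(C(C)C)C(C)C)cc1OCC=C
F7 | step 8 | (4R)-4-benzyl-3-{(2R)-3-[2-(allyloxy)-4-(triisopropylsilyloxy)phenyl]-2-[4-(3-methylbut-2-enyloxy)-2-(triisopropylsilyloxy)phenyl]propanoyl}oxazolidin-2-one | O=C([C@H](Cc1ccc(O[Si](C(C)C)(C(C)C)C(C)C)cc1OCC=C)c1ccc(OCC=C(C)C)cc1O[Si](C(C)C)(C(C)C)C(C)C)N1C(=O)OC[C@H]1Cc1ccccc1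
F8 | step 8 | (2R)-3-[2-(allyloxy)-4-(triisopropylsilyloxy)phenyl]-2-[4-(3-methylbut-2-enyloxy)-2-(triisopropylsilyloxy)phenyl]propan-1-ol | OC[C@H](Cc1ccc(O[Si](C(C)C)(C(C)C)C(C)C)cc1OCC=C)c1ccc(OCC=C(C)C)cc1O[Si](C(C)C)(C(C)C)C(C)C
F9 | step 11 | 4-hydroxy-5-(2-methylbut-3-en-2-yl)-2-(triisopropylsilyloxy)benzaldehyde | O=Cc1cc(C(C)(C)C=C)c(O)cc1O[Si](C(C)C)(C(C)C)C(C)C
F10 | step 11 | 5-(2-methylbut-3-en-2-yl)-4-(3-methylbut-2-enyloxy)-2-(triisopropylsilyloxy)benzaldehyde | O=Cc1cc(C(C)(C)C=C)c(OCC=C(C)C)cc1O[Si](C(C)C)(C(C)C)C(C)C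
F11 | step 11 | triisopropyl[2-(2-methoxyvinyl)-4-(2-methylbut-3-en-2-yl)-5-(3-methylbut-2-enyloxy)phenoxy]silane (E/Z mixture) | COC=Cc1cc(C(C)(C)C=C)c(OCC=C(C)C)cc1O[Si](C(C)C)(C(C)C)C(C)C
F12 | step 11 | 2-[5-(2-methylbut-3-en-2-yl)-4-(3-methylbut-2-enyloxy)-2-(triisopropylsilyloxy)phenyl]acetaldehyde | O=CCc1cc(C(C)(C)C=C)c(OCC=C(C)C)cc1O[Si](C(C)C)(C(C)C)C(C)C
F13 | step 11 | (2R)-2-[diphenyl(trimethylsilyloxy)methyl]-1-{(E)-2-[5-(2-methylbut-3-en-2-yl)-4-(3-methylbut-2-enyloxy)-2-(triisopropylsilyloxy)phenyl]vinyl}pyrrolidine | C=CC(C)(C)c1cc(/C=C/N2CCC[C@@H]2C(c2ccccc2)(c2ccccc2)O[Si](C)(C)C)c(O[Si](C(C)C)(C(C)C)C(C)C)cc1OCC=C(C)C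
F14 | step 11 | (2R)-2-[diphenyl(trimethylsilyloxy)methyl]-1-{(3R)-3-[5-(2-methylbut-3-en-2-yl)-4-(3-methylbut-2-enyloxy)-2-(triisopropylsilyloxy)phenyl]-7-(triisopropylsilyloxy)chroman-2-yl}pyrrolidine | C=CC(C)(C)c1cc([C@@H]2C(N3CCC[C@@H]3C(c3ccccc3)(c3ccccc3)O[Si](C)(C)C)Oc3cc(O[Si](C(C)C)(C(C)C)C(C)C)ccc3C2)c(O[Si](C(C)C)(C(C)C)C(C)C)cc1OCC=C(C)C
F15 | step 11 | (3R)-3-[5-(2-methylbut-3-en-2-yl)-4-(3-methylbut-2-enyloxy)-2-(triisopropylsilyloxy)phenyl]-7-(triisopropylsilyloxy)chroman-2-ol (both anomers at C2) | C=CC(C)(C)c1cc([C@@H]2C(O)Oc3cc(O[Si](C(C)C)(C(C)C)C(C)C)ccc3C2)c(O[Si](C(C)C)(C(C)C)C(C)C)cc1OCC=C(C)C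
F16 | step 11 | 2-{(2R)-3-hydroxy-2-[5-(2-methylbut-3-en-2-yl)-4-(3-methylbut-2-enyloxy)-2-(triisopropylsilyloxy)phenyl]propyl}-5-(triisopropylsilyloxy)phenol | C=CC(C)(C)c1cc([C@H](CO)Cc2ccc(O[Si](C(C)C)(C(C)C)C(C)C)cc2O)c(O[Si](C(C)C)(C(C)C)C(C)C)cc1OCC=C(C)C
F17 | step 7 | triisopropyl[5-(3-methylbut-2-enyloxy)-2-vinylphenoxy]silane | C=Cc1ccc(OCC=C(C)C)cc1O[Si](C(C)C)(C(C)C)C(C)C
F18 | step 7 | 9-{2-[4-(3-methylbut-2-enyloxy)-2-(triisopropylsilyloxy)phenyl]ethyl}-9-borabicyclo[3.3.1]nonane | CC(C)=CCOc1ccc(CCB2C3CCCC2CCC3)c(O[Si](C(C)C)(C(C)C)C(C)C)c1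
F19 | step 7 | 2-[4-(3-methylbut-2-enyloxy)-2-(triisopropylsilyloxy)phenyl]ethanol | OCCc1ccc(OCC=C(C)C)cc1O[Si](C(C)C)(C(C)C)C(C)C
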